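**Leftover target.** The south run leaves target standing after its peak: from 30.0 min to 50.0 min it falls while isomer climbs. I read that as target draining into isomer, and I want the drain constant: isomer gained per minute per unit of target present.

| flask | solid substrate | temperature | remark | time |
|---|---|---|---|---|
| south | 0.034 M | 85 °C | run made earlier |  |
| north | 0.075 M | 102 °C | run made earlier |  |
| midnight | 0.050 M | 90 °C |  | 1.0 h |
| spring | 0.050 M |  | at 115 °C until 40 min, from then on at 90 °C | 1.0 h |
| noon | 0.050 M | 115 °C |  | 1.0 h |

- south (time / min: target / %, isomer of the product / %): 4.00: 6.8, 2.4; 6.00: 9.5, 0; 8.00: 14.1, 1.0; 15.0: 28.3, 2.0; 20.0: 31.9, 4.5; 30.0: 31.0, 9.0; 50.0: 27.7, 16.0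
- north (time / min: target / %, isomer of the product / %): 2.00: 0.9, 0; 3.00: 3.4, 0.2; 4.00: 3.0, 0.9; 8.00: 6.9, 2.8; 12.0: 7.9, 2.3; 15.0: 9.8, 5.3; 30.0: 14.3, 13.5

(scatter of a reading: 1 percentage point)

- the best flask by share of target in all that became target or isomer of the product; "all alike" if 1.5 percentage points covers them all (midnight / spring / noon / all alike)
- share of target in all that became target or isomer of the product, midnight
- share of target in all that became target or isomer of the product, spring
- share of target in all that became target or isomer of the product, noon

- solid, in amounts per volume of the solution: solid substrate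
- at the start none of the solid substrate is in solution
- what has only dissolved of solid substrate counts as not reacted

**First way.** South's last interval reads 0.0119 /min, north's last interval 0.0454 /min.

**Second way.** Under a steady feed, isomer over target starts as half the drain count, constant times time. South at 20.0 min gives 0.0141 /min, which agrees within the 1 percentage point scatter on 4.5% of isomer. North at 30.0 min gives 0.0629 /min, higher than the first way.

**The cheat.** North's count is 1.36, too large for the short form. That form gives 0.680, the full steady-feed ratio gives 0.830, and the reading is 0.944. So the second way cheats in north, and I keep the first.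

**Decade span.** In logarithms the two constants give 29.3 K, the decade span: the degrees that multiply the drain constant tenfold. The counts are then 1.06 for midnight, 5.39 for spring and 7.56 for noon. If I take the feed as steady to the end, the full form turns these into shares of target (selectivity) of 61.7%, 18.5% and 13.2%.

**The forecast.** It names midnight as best, with 50%, 17% and 5%, and warns: “Uncertainty about when the feed stops is the main risk, especially for spring”. My figures differ from these, most at midnight, but the order is the same.

**The result.** The flasks give 48.1% at midnight, 31.0% at spring and 25.8% at noon, so midnight is best. Noon lands above my figure and the forecast's, and at 10.0 h it reads 25.7%, the same share. My count of 7.56 puts noon many drain lives along, and there my one-way form keeps falling toward zero while the noon flask's share holds still.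

    isomer of the product ⇌ starting material (k = 1.90 × 10⁻⁵ /s, Ea = 123 kJ/mol)
    starting material ⇌ target (K = 0.520, k = 0.00440 /s, Ea = 98.0 kJ/mol, ΔH = −20.0 kJ/mol)
    target ⇌ isomer of the product (K = 3.00, k = 3.30 × 10⁻⁴ /s, Ea = 104 kJ/mol, ΔH = −2.00 kJ/mol)
    starting material ⇌ dormant form (K = 0.720, k = 1.20 × 10⁻⁴ /s, Ea = 111 kJ/mol, ΔH = 5.00 kJ/mol)
    starting material → decomposition product (k = 1.40 × 10⁻⁶ /s, Ea = 115 kJ/mol)
    solid substrate ⇌ starting material, rate k6*(cs6 - [starting material]) while solid is left; crystals form when [starting material] > cs6 (solubility = 41.0 mM, k = 0.00110 /s)
    (constants at 90 °C)

**Colder neighbour.** Midnight's flask at 65 °C: the decade span gives a count of 0.149, small enough for the short form, so a share of 93.1%. The computed flask gives 94.3%.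

Readings and results were computed for an exercise; scatter was added.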